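**Retrosynthetic overview**
- Target ⇒ late C3 hydroxymethylation (Morita–Baylis–Hillman) and side-chain cross-metathesis of a methacrylate; both esters are put on by plain O-acylation.
- Cyclohexenone core ⇐ one-carbon ring expansion (diazo insertion with 1,2-shift of a ring CH2) of a 2-acyloxy-3-isopropyl-4-silyloxycyclopentanone, then dehydrogenation of the enol silane that the expansion delivers.
- Cyclopentanone ⇐ Rubottom oxidation of the enol silane from an alkoxide-directed syn 1,4-isopropylation of (S)-4-hydroxycyclopent-2-en-1-one.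
- Ring order: the five-membered ring comes with the starting material; the six-membered ring is made from it by the ring expansion; no other ring is formed.

Assumption: (S)-4-hydroxycyclopent-2-en-1-one (compound 1) is bought as the single enantiomer.

**Step 1**
Reactants: 1 (S)-4-hydroxycyclopent-2-en-1-one; 2 isopropylmagnesium chloride
Product: 5 (3R,4S)-3-isopropyl-1,4-bis[(triethylsilyl)oxy]cyclopent-1-ene, via alkoxyzincate 3 (not isolated), via zinc magnesium enolate 4 (not isolated)
Conditions: iPrMgCl (3.0 equiv), ZnCl2 (1.0 equiv), THF, 0 °C; add 1, −78 → −20 °C; then Et3SiCl (2.5 equiv), Et3N, DMPU, −78 → 0 °C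
Reagents that add atoms: chlorotriethylsilane, CC[Si](Cl)(CC)CC
Why: Proposed new method: alkoxide-directed syn 1,4-isopropylation (conjugate addition) through a substrate-bound zincate – the hydroxyl of 1 protonates one Zn–C bond of iPr3ZnMgCl to give alkoxy(diisopropyl)zincate 3, whose isopropyl group can reach the enone β-carbon only across the oxygen-bearing face (five-centre O–Zn–C···C transfer), so the new C–C bond and the C3 stereocentre are set cis to oxygen, 1,2-addition is out of reach for the tethered group and disfavoured for a soft zincate, and the regiodefined enolate 4 is captured on oxygen together with the alkoxide; closest known reactivity: hydroxyl-directed cis conjugate delivery of alkynyl groups from alanes to 4-hydroxycyclopent-2-enones, alkoxide-directed 1,4-additions of RMgX to quinol alkoxides, and undirected conjugate addition of triorganozincates to cycloalkenones.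

**Step 2**
Reactants: 5 (3R,4S)-3-isopropyl-1,4-bis[(triethylsilyl)oxy]cyclopent-1-ene
Product: 7 (2R,3R,4S)-2-hydroxy-3-isopropyl-4-[(triethylsilyl)oxy]cyclopentan-1-one, via silyloxy epoxide 6 (not isolated)
Conditions: DMDO (1.1 equiv), acetone/CH2Cl2, −78 → −20 °C; then 10% aq. citric acid, THF, 0 °C
Reagents that add atoms: dimethyldioxirane, CC1(C)OO1
Why: Rubottom oxidation – DMDO epoxidises the enol silane on the face opposite the C3 isopropyl and C4 silyloxy groups, and mild acid opens silyloxy epoxide 6 to the α-hydroxy ketone with the new C2 oxygen trans to isopropyl while the alkyl triethylsilyl ether survives.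

**Step 3**
Reactants: 7 (2R,3R,4S)-2-hydroxy-3-isopropyl-4-[(triethylsilyl)oxy]cyclopentan-1-one; 8 methacryloyl chloride
Product: 9 (1R,2R,3S)-2-isopropyl-5-oxo-3-[(triethylsilyl)oxy]cyclopentyl 2-methylprop-2-enoate
Conditions: Et3N, DMAP (cat.), CH2Cl2, −20 → 0 °C
Reagents that add atoms: none
Why: DMAP-catalysed O-acylation of the unhindered α-ketol hydroxyl; no stereocentre is touched and the low temperature avoids β-elimination of the silyloxy group.

**Step 4**
Reactants: 9 (1R,2R,3S)-2-isopropyl-5-oxo-3-[(triethylsilyl)oxy]cyclopentyl 2-methylprop-2-enoate; 10 (trimethylsilyl)diazomethane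
Product: 12 (1R,5S,6R)-6-isopropyl-2-oxo-5-[(triethylsilyl)oxy]cyclohex-3-en-1-yl 2-methylprop-2-enoate, via enol silane 11 (not isolated)
Conditions: Sc(OTf)3 (10 mol%), toluene, −40 → 0 °C; then Pd(OAc)2 (1.1 equiv), MeCN, 25 °C
Reagents that add atoms: none
Why: Lewis-acid-catalysed diazoalkane ring expansion (1,2-alkyl shift with loss of N2) – the unsubstituted C4 methylene migrates rather than the hindered, electron-poor acyloxy-bearing C1, the C-to-O silyl shift gives enol silane 11 at the inserted carbon only (which also stops a second insertion), and Saegusa–Ito oxidation turns it into the enone; the three stereocentres are not involved and the methacrylate does not undergo dipolar cycloaddition at this temperature.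

**Step 5**
Reactants: 12 (1R,5S,6R)-6-isopropyl-2-oxo-5-[(triethylsilyl)oxy]cyclohex-3-en-1-yl 2-methylprop-2-enoate; 13 2-methylpropanoyl chloride
Product: 15 (1R,5S,6S)-6-isopropyl-5-[(2-methylpropanoyl)oxy]-2-oxocyclohex-3-en-1-yl 2-methylprop-2-enoate, via allylic alcohol 14 (not isolated)
Conditions: HF·pyridine, THF/pyridine, 0 °C; then 13, DMAP (cat.), 0 → 25 °C
Reagents that add atoms: none
Why: Fluoride desilylation followed by O-acylation in the same flask; the C5–O bond is never broken, so the cis relation to isopropyl set in step 1 is kept.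

**Step 6**
Reactants: 15 (1R,5S,6S)-6-isopropyl-5-[(2-methylpropanoyl)oxy]-2-oxocyclohex-3-en-1-yl 2-methylprop-2-enoate; 16 (Z)-but-2-ene-1,4-diol
Product: 17 (1R,5S,6S)-6-isopropyl-5-[(2-methylpropanoyl)oxy]-2-oxocyclohex-3-en-1-yl (2E)-4-hydroxy-2-methylbut-2-enoate
Conditions: second-generation Hoveyda–Grubbs catalyst RuCl2(H2IMes)(=CH-C6H4-2-OiPr) (10 mol%), 16 (5 equiv), CH2Cl2/THF, 40 °C
Reagents that add atoms: none
Why: Olefin cross-metathesis of the 1,1-disubstituted methacrylate with the symmetrical allylic diol gives the trisubstituted enoate as the E isomer under thermodynamic control, while the conjugated ring alkene is inert.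

**Step 7**
Reactants: 17 (1R,5S,6S)-6-isopropyl-5-[(2-methylpropanoyl)oxy]-2-oxocyclohex-3-en-1-yl (2E)-4-hydroxy-2-methylbut-2-enoate; 18 formaldehyde
Product: 19 (1R,5S,6S)-3-(hydroxymethyl)-6-isopropyl-5-[(2-methylpropanoyl)oxy]-2-oxocyclohex-3-en-1-yl (2E)-4-hydroxy-2-methylbut-2-enoate
Conditions: 37% aq. CH2O (3 equiv), DMAP (0.2 equiv), THF/H2O, 25 °C
Reagents that add atoms: none
Why: Morita–Baylis–Hillman hydroxymethylation – DMAP adds reversibly to C4, the enolate takes formaldehyde at C3 and loss of DMAP restores the enone; no stereocentre is formed and the side-chain enoate, being β-substituted, does not compete.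

**Compound list**
1 | (S)-4-hydroxycyclopent-2-en-1-one | O=C1C=C[C@@H](O)C1 | starting material
2 | isopropylmagnesium chloride | CC(C)[Mg]Cl | starting material
3 | chloromagnesium diisopropyl{[(1S)-4-oxocyclopent-2-en-1-yl]oxy}zincate | O=C1C=C[C@@H](O[Zn-](C(C)C)C(C)C)C1.[Mg+]Cl | intermediate
4 | chloromagnesium (3R,4S)-3-isopropyl-4-[(isopropylzincio)oxy]cyclopent-1-en-1-olate | Cl[Mg]OC1=C[C@@H](C(C)C)[C@@H](O[Zn]C(C)C)C1 | intermediate
5 | (3R,4S)-3-isopropyl-1,4-bis[(triethylsilyl)oxy]cyclopent-1-ene (isopropyl cis to the C4 oxygen) | CC[Si](CC)(CC)OC1=C[C@@H](C(C)C)[C@@H](O[Si](CC)(CC)CC)C1 | intermediate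
6 | (1R,3S,4R,5R)-4-isopropyl-1,3-bis[(triethylsilyl)oxy]-6-oxabicyclo[3.1.0]hexane (epoxide oxygen anti to isopropyl) | CC[Si](CC)(CC)O[C@@]12O[C@@H]1[C@@H](C(C)C)[C@@H](O[Si](CC)(CC)CC)C2 | intermediate
7 | (2R,3R,4S)-2-hydroxy-3-isopropyl-4-[(triethylsilyl)oxy]cyclopentan-1-one | O=C1[C@H](O)[C@@H](C(C)C)[C@@H](O[Si](CC)(CC)CC)C1 | intermediate
8 | methacryloyl chloride (2-methylprop-2-enoyl chloride) | C=C(C)C(=O)Cl | starting material
9 | (1R,2R,3S)-2-isopropyl-5-oxo-3-[(triethylsilyl)oxy]cyclopentyl 2-methylprop-2-enoate | O=C1[C@H](OC(=O)C(C)=C)[C@@H](C(C)C)[C@@H](O[Si](CC)(CC)CC)C1 | intermediate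
10 | (trimethylsilyl)diazomethane | C[Si](C)(C)C=[N+]=[N-] | starting material
11 | (1R,5S,6R)-6-isopropyl-5-[(triethylsilyl)oxy]-2-[(trimethylsilyl)oxy]cyclohex-2-en-1-yl 2-methylprop-2-enoate | C=C(C)C(=O)O[C@H]1C(O[Si](C)(C)C)=CC[C@H](O[Si](CC)(CC)CC)[C@@H]1C(C)C | intermediate
12 | (1R,5S,6R)-6-isopropyl-2-oxo-5-[(triethylsilyl)oxy]cyclohex-3-en-1-yl 2-methylprop-2-enoate | C=C(C)C(=O)O[C@H]1C(=O)C=C[C@H](O[Si](CC)(CC)CC)[C@@H]1C(C)C | intermediate
13 | 2-methylpropanoyl chloride (isobutyryl chloride) | CC(C)C(=O)Cl | starting material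
14 | (1R,5S,6S)-5-hydroxy-6-isopropyl-2-oxocyclohex-3-en-1-yl 2-methylprop-2-enoate | C=C(C)C(=O)O[C@H]1C(=O)C=C[C@H](O)[C@@H]1C(C)C | intermediate
15 | (1R,5S,6S)-6-isopropyl-5-[(2-methylpropanoyl)oxy]-2-oxocyclohex-3-en-1-yl 2-methylprop-2-enoate | C=C(C)C(=O)O[C@H]1C(=O)C=C[C@H](OC(=O)C(C)C)[C@@H]1C(C)C | intermediate
16 | (Z)-but-2-ene-1,4-diol | OC/C=C\CO | starting material
17 | (1R,5S,6S)-6-isopropyl-5-[(2-methylpropanoyl)oxy]-2-oxocyclohex-3-en-1-yl (2E)-4-hydroxy-2-methylbut-2-enoate | C/C(=C\CO)C(=O)O[C@H]1C(=O)C=C[C@H](OC(=O)C(C)C)[C@@H]1C(C)C | intermediate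
18 | formaldehyde | C=O | starting material
19 | (1R,5S,6S)-3-(hydroxymethyl)-6-isopropyl-5-[(2-methylpropanoyl)oxy]-2-oxocyclohex-3-en-1-yl (2E)-4-hydroxy-2-methylbut-2-enoate | C/C(=C\CO)C(=O)O[C@H]1C(=O)C(CO)=C[C@H](OC(=O)C(C)C)[C@@H]1C(C)C | target

**Totals.** Total step count: 7. Longest linear sequence: 7 steps (1 → 19); all other starting materials are bought.

**Three steps most likely to fail**

Step 1 (the proposed new method). The risks are undirected delivery of isopropyl to the face anti to oxygen by a second zincate molecule, and sluggish silylation of the zinc alkoxide. The fallback uses known chemistry, sets out from 1 and sets the isopropyl centre by hydride delivery instead of carbon delivery. Compound 1 is silylated (Et3SiCl, imidazole, DMF) to (S)-4-[(triethylsilyl)oxy]cyclopent-2-en-1-one F1. Ordinary anti conjugate addition of 2 (CuBr·SMe2 10 mol%, Me3SiCl, THF, −78 °C) gives (3S,4S)-3-isopropyl-4-[(triethylsilyl)oxy]-1-[(trimethylsilyl)oxy]cyclopent-1-ene F2. Saegusa–Ito oxidation with Pd(OAc)2 in MeCN erases the wrongly set centre and gives (S)-3-isopropyl-4-[(triethylsilyl)oxy]cyclopent-2-en-1-one F3. RhCl(PPh3)3-catalysed 1,4-hydrosilylation with Et3SiH then puts hydrogen on C3 anti to the silyloxy group, which leaves isopropyl cis to it, and the sequence comes back to the route at 5.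

Step 4 (ring expansion and dehydrogenation). The risks are attack of the diazo reagent on the methacrylate, epoxide formation in place of the shift, and loss of material during the palladium step. The fallback sets out from 7 and moves the ring expansion ahead of the first acylation, so that the diazo compound meets only silyl ethers. The hydroxyl of 7 is capped (Me3SiCl, imidazole, CH2Cl2) to give (2R,3S,4S)-3-isopropyl-4-[(triethylsilyl)oxy]-2-[(trimethylsilyl)oxy]cyclopentan-1-one F4. Homologation with 10 under Sc(OTf)3 gives (4S,5S,6R)-5-isopropyl-4-[(triethylsilyl)oxy]-1,6-bis[(trimethylsilyl)oxy]cyclohex-1-ene F5, which Pd(OAc)2 oxidises to (4S,5S,6R)-5-isopropyl-4-[(triethylsilyl)oxy]-6-[(trimethylsilyl)oxy]cyclohex-2-en-1-one F6. Selective hydrolysis of the trimethylsilyl ether (citric acid, MeOH/H2O, 0 °C) gives (4S,5R,6R)-6-hydroxy-5-isopropyl-4-[(triethylsilyl)oxy]cyclohex-2-en-1-one F7. Acylation with 8 (Et3N, DMAP) comes back to the route at 12.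

Step 7 (Morita–Baylis–Hillman on the fully functionalised enone). The risks are slow addition next to the C5 ester and ester cleavage in aqueous DMAP. The fallback sets out from 17 and uses halogenation and cross-coupling under anhydrous conditions. α-Iodination (I2, pyridine, CH2Cl2, 0 °C) gives (1R,5R,6S)-3-iodo-6-isopropyl-5-[(2-methylpropanoyl)oxy]-2-oxocyclohex-3-en-1-yl (2E)-4-hydroxy-2-methylbut-2-enoate F8. Stille coupling with the reagent (tributylstannyl)methanol under Pd(PPh3)4 (zerovalent palladium) in dioxane at 80 °C comes back to the route at 19.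

**Further compounds**
F1 | step 1 | (S)-4-[(triethylsilyl)oxy]cyclopent-2-en-1-one | O=C1C=C[C@@H](O[Si](CC)(CC)CC)C1
F2 | step 1 | (3S,4S)-3-isopropyl-4-[(triethylsilyl)oxy]-1-[(trimethylsilyl)oxy]cyclopent-1-ene | C[Si](C)(C)OC1=C[C@H](C(C)C)[C@@H](O[Si](CC)(CC)CC)C1
F3 | step 1 | (S)-3-isopropyl-4-[(triethylsilyl)oxy]cyclopent-2-en-1-one | O=C1C=C(C(C)C)[C@@H](O[Si](CC)(CC)CC)C1
F4 | step 4 | (2R,3S,4S)-3-isopropyl-4-[(triethylsilyl)oxy]-2-[(trimethylsilyl)oxy]cyclopentan-1-one | O=C1[C@H](O[Si](C)(C)C)[C@@H](C(C)C)[C@@H](O[Si](CC)(CC)CC)C1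
F5 | step 4 | (4S,5S,6R)-5-isopropyl-4-[(triethylsilyl)oxy]-1,6-bis[(trimethylsilyl)oxy]cyclohex-1-ene | C[Si](C)(C)O[C@H]1C(O[Si](C)(C)C)=CC[C@H](O[Si](CC)(CC)CC)[C@@H]1C(C)C
F6 | step 4 | (4S,5S,6R)-5-isopropyl-4-[(triethylsilyl)oxy]-6-[(trimethylsilyl)oxy]cyclohex-2-en-1-one | C[Si](C)(C)O[C@H]1C(=O)C=C[C@H](O[Si](CC)(CC)CC)[C@@H]1C(C)C
F7 | step 4 | (4S,5R,6R)-6-hydroxy-5-isopropyl-4-[(triethylsilyl)oxy]cyclohex-2-en-1-one | O[C@H]1C(=O)C=C[C@H](O[Si](CC)(CC)CC)[C@@H]1C(C)C
F8 | step 7 | (1R,5R,6S)-3-iodo-6-isopropyl-5-[(2-methylpropanoyl)oxy]-2-oxocyclohex-3-en-1-yl (2E)-4-hydroxy-2-methylbut-2-enoate | C/C(=C\CO)C(=O)O[C@H]1C(=O)C(I)=C[C@H](OC(=O)C(C)C)[C@@H]1C(C)C
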